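**Retrosynthetic overview**
1. The target ← its tetra-O-benzyl ether ← a 2'-hydroxychalcone (I2/DMSO closure of ring C of the apigenin unit) ← a ring B aldehyde plus 2-hydroxy-4,6-bis(benzyloxy)acetophenone.
2. The strategy rests on C8 of ring A of the 7-O-methylflavone unit: it sits between the ring-oxygen-bearing C8a and the methoxy-bearing C7 and carries C3' of ring B of the apigenin unit, ortho to the 4'-OH. This carbon is therefore brought in as the benzylic CH2 of 2-hydroxyphenylacetic acid, and the biaryl bond is never made by coupling.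
3. Ring A (C4a, C5, C6, C7, C8, C8a) ← dianion Claisen closure (C5–C6 bond) of a 2-(1-aryl-2-oxopropyl)-4-pyranone-3-carboxylate ← lateral C-acetylation of a 2-benzyl-4-pyranone-3-carboxylate.
4. The 4-pyranone (ring C of the methylated unit) ← β-keto ester (arylacetic acid + malonate half ester) + arylpropioloyl chloride (from 4-benzyloxybenzaldehyde).
5. Ring order: pyranone ring C of the methylated unit, then its benzene ring A, last pyranone ring C of the apigenin unit; the other four benzene rings are purchased.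

Key step: step 12

Assumption: the target carries no descriptor for the biaryl axis, so the axis is treated as configurationally undefined and no atroposelective measure is planned; β-dicarbonyl intermediates are written as keto tautomers.

**Step 1**
Reactants: 1 2-hydroxyphenylacetic acid
Product: 2 methyl 2-(2-hydroxyphenyl)acetate
Conditions: MeOH, H2SO4 (cat.), reflux
Reagents that add atoms: methanol, CO
Why: Fischer esterification in excess methanol, which also reopens any benzofuran-2(3H)-one formed under acid, should give the phenolic methyl ester.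

**Step 2**
Reactants: 2 methyl 2-(2-hydroxyphenyl)acetate
Product: 3 methyl 2-(5-bromo-2-hydroxyphenyl)acetate
Conditions: NBS (1.0 equiv), MeCN, 0 °C to rt
Reagents that add atoms: N-bromosuccinimide, O=C1CCC(=O)N1Br
Why: Electrophilic aromatic bromination directed by the free phenol should go para to OH, the position that later carries the apigenin unit, under ionic conditions that spare the benzylic CH2.

**Step 3**
Reactants: 3 methyl 2-(5-bromo-2-hydroxyphenyl)acetate
Product: 4 methyl 2-(2-benzyloxy-5-bromophenyl)acetate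
Conditions: BnBr, K2CO3, acetone, reflux
Reagents that add atoms: benzyl bromide, BrCc1ccccc1
Why: Williamson etherification of the phenoxide with a base too weak to alkylate the ester α-carbon should give the benzyl ether.

**Step 4**
Reactants: 4 methyl 2-(2-benzyloxy-5-bromophenyl)acetate
Product: 5 2-(2-benzyloxy-5-bromophenyl)acetic acid
Conditions: LiOH, THF/H2O, rt; then aq HCl
Reagents that add atoms: lithium hydroxide, [Li+].[OH-] (the hydroxide oxygen becomes the acid OH)
Why: Saponification of an unhindered methyl ester should free the acid for chain extension without touching the aryl bromide or the benzyl ether.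

**Step 5**
Reactants: 5 2-(2-benzyloxy-5-bromophenyl)acetic acid; 6 potassium monomethyl malonate
Product: 9 methyl 4-(2-benzyloxy-5-bromophenyl)-3-oxobutanoate, via acyl imidazolide 7 (not isolated), via acylmalonic half ester 8 (not isolated)
Conditions: CDI, THF, rt; then 6, MgCl2, Et3N, THF/MeCN, rt to 50 °C; aq HCl
Reagents that add atoms: 1,1'-carbonyldiimidazole, O=C(n1ccnc1)n1ccnc1 (its imidazolyl group stands in intermediate 7 only)
Why: Masamune–Brooks homologation: the magnesium enolate of the malonate half ester is acylated by the imidazolide and the adduct loses CO2, which should give the β-keto ester carrying C4a and C5 of the methylated unit.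

**Step 6**
Reactants: 10 4-benzyloxybenzaldehyde
Product: 11 1-benzyloxy-4-(2,2-dibromovinyl)benzene
Conditions: CBr4, PPh3, CH2Cl2, 0 °C
Reagents that add atoms: carbon tetrabromide, BrC(Br)(Br)Br
Why: First stage of the Corey–Fuchs sequence, a Wittig-type olefination by the dibromomethylene ylide formed from CBr4 and PPh3, should give the dibromoalkene.

**Step 7**
Reactants: 11 1-benzyloxy-4-(2,2-dibromovinyl)benzene
Product: 13 3-(4-benzyloxyphenyl)propiolic acid, via lithium acetylide 12 (not isolated)
Conditions: n-BuLi (2.1 equiv), THF, −78 °C; then CO2, −78 °C to rt; aq HCl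
Reagents that add atoms: carbon dioxide, O=C=O; n-butyllithium, [Li]CCCC (its lithium stands in intermediate 12 only)
Why: Second stage of the Corey–Fuchs sequence (bromine–lithium exchange, elimination and rearrangement to the lithium acetylide), followed by carboxylation, should give the arylpropiolic acid at a temperature at which the benzyl ether is inert.

**Step 8**
Reactants: 13 3-(4-benzyloxyphenyl)propiolic acid
Product: 14 3-(4-benzyloxyphenyl)propioloyl chloride
Conditions: (COCl)2, DMF (cat.), CH2Cl2, 0 °C to rt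
Reagents that add atoms: oxalyl chloride, O=C(Cl)C(=O)Cl
Why: Acid chloride formation through the Vilsmeier-type chloroiminium catalyst at low temperature should avoid HCl addition to the alkyne; the crude chloride is used at once.

**Step 9**
Reactants: 9 methyl 4-(2-benzyloxy-5-bromophenyl)-3-oxobutanoate; 14 3-(4-benzyloxyphenyl)propioloyl chloride
Product: 15 methyl 4-(2-benzyloxy-5-bromophenyl)-2-[3-(4-benzyloxyphenyl)prop-2-ynoyl]-3-oxobutanoate
Conditions: MgCl2, pyridine, CH2Cl2, 0 °C to rt; aq HCl work-up
Reagents that add atoms: none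
Why: Rathke-type soft enolization gives the chelated magnesium enolate at C2 of the β-keto ester, which should be acylated on carbon by the acid chloride to the enolized tricarbonyl ynone.

**Step 10**
Reactants: 15 methyl 4-(2-benzyloxy-5-bromophenyl)-2-[3-(4-benzyloxyphenyl)prop-2-ynoyl]-3-oxobutanoate
Product: 16 methyl 2-(2-benzyloxy-5-bromobenzyl)-6-(4-benzyloxyphenyl)-4-oxo-4H-pyran-3-carboxylate
Conditions: K2CO3 (cat.), acetone, rt
Reagents that add atoms: none
Why: The enol oxygen of the arylacetyl ketone adds to the β-carbon of the ynone in a 6-endo-dig oxa-Michael closure (the 5-exo mode would be an anti-Michael addition and the ester oxygen is the poorer nucleophile), which should give the 4-pyranone with its ring oxygen already on the future C8a.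

**Step 11**
Reactants: 16 methyl 2-(2-benzyloxy-5-bromobenzyl)-6-(4-benzyloxyphenyl)-4-oxo-4H-pyran-3-carboxylate; 17 acetyl chloride
Product: 19 methyl 2-[1-(2-benzyloxy-5-bromophenyl)-2-oxopropyl]-6-(4-benzyloxyphenyl)-4-oxo-4H-pyran-3-carboxylate, via lithium dienolate 18 (not isolated)
Conditions: LiN(SiMe3)2 (2.1 equiv), THF, −78 °C; then AcCl, −78 to −20 °C; aq NH4Cl; crude with DMAP (cat.), CH2Cl2, rt
Reagents that add atoms: lithium bis(trimethylsilyl)amide, [Li]N([Si](C)(C)C)[Si](C)(C)C (its lithium stands in intermediate 18 only)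
Why: Lateral metalation of a 2-alkyl-4-pyranone: the CH2 is acidified by the aryl ring and, through C2=C3, by the C4 ketone and the ester, so dienolate 18 should be acetylated at the exocyclic carbon (C3 is fully substituted), the second equivalent of base holding the more acidic product as its enolate and DMAP moving any O-acetyl isomer to carbon.

**Step 12**
Reactants: 19 methyl 2-[1-(2-benzyloxy-5-bromophenyl)-2-oxopropyl]-6-(4-benzyloxyphenyl)-4-oxo-4H-pyran-3-carboxylate
Product: 22 8-(2-benzyloxy-5-bromophenyl)-2-(4-benzyloxyphenyl)-5,7-dihydroxychromen-4-one, via dilithium dianion 20 (not isolated), via trione tautomer 21 (not isolated)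
Conditions: LiN(iPr)2 (3.0 equiv), THF, −78 to 0 °C; then 1 M HCl
Reagents that add atoms: lithium diisopropylamide, [Li]N(C(C)C)C(C)C (its lithium stands in intermediate 20 only)
Why: Proposed new method: the first equivalent of base removes the strongly acidic C–H flanked by the aryl group, the ketone and the pyranone, and the second deprotonates the ketone methyl to give dianion 20, whose terminal carbon adds to the ester carbonyl on pyranone C3 and expels methoxide, forming the C5–C6 bond. The closest known reaction type is the base-mediated Claisen (Dieckmann-type) cyclization of methyl 2-(2-oxopropyl)benzoates to naphthalene-1,3-diols, supported by the lateral-anion chemistry of 2-alkyl-4-pyranones and the biomimetic Claisen folding of polyketo esters to phloroglucinols. The closure is 6-exo-trig and builds benzene ring A (C4a, C5, C6, C7, C8, C8a) of the methylated flavone unit, trione 21 then enolizing irreversibly to the resorcinol, which drives the sequence. No stereocenter is created, and the racemic sp3 carbon of 19 becomes aromatic C8. The step needs attack by the methyl carbanion and not lactonization through the enolate oxygen or base attack at pyranone C6; this should be secured by the much higher nucleophilicity of the dianion terminus, by the low electrophilicity of the pyranone once it is part of the anion, and by the fact that methoxide reopens any enol lactone whereas aromatization is irreversible. The 8-aryl regiochemistry and the free, non-chelated 7-OH are fixed by the connectivity of 19, so no 6-aryl isomer can arise.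

**Step 13**
Reactants: 22 8-(2-benzyloxy-5-bromophenyl)-2-(4-benzyloxyphenyl)-5,7-dihydroxychromen-4-one
Product: 23 8-(2-benzyloxy-5-bromophenyl)-2-(4-benzyloxyphenyl)-5-hydroxy-7-methoxychromen-4-one
Conditions: MeI (1.1 equiv), K2CO3, acetone, rt to 40 °C
Reagents that add atoms: iodomethane, CI
Why: Williamson methylation with one equivalent of MeI should take the more acidic, non-chelated 7-OH, since the 5-OH is held in a hydrogen bond to C4=O and is far less nucleophilic.

**Step 14**
Reactants: 23 8-(2-benzyloxy-5-bromophenyl)-2-(4-benzyloxyphenyl)-5-hydroxy-7-methoxychromen-4-one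
Product: 24 4-benzyloxy-3-[2-(4-benzyloxyphenyl)-5-hydroxy-7-methoxy-4-oxochromen-8-yl]benzaldehyde
Conditions: CO/H2 (1:1, 5 bar), Pd(OAc)2 (cat.), P(1-adamantyl)2(n-Bu) (cat.), TMEDA, toluene, 100 °C
Reagents that add atoms: carbon monoxide, [C-]#[O+]
Why: Palladium-catalysed reductive carbonylation (formylation) of the unhindered aryl bromide with synthesis gas should give the aldehyde, the homogeneous phosphine complex under CO leaving the benzyl ethers and the chromone untouched.

**Step 15**
Reactants: 25 2,4,6-trihydroxyacetophenone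
Product: 26 2-hydroxy-4,6-bis(benzyloxy)acetophenone
Conditions: BnBr (2.1 equiv), K2CO3, DMF, rt
Reagents that add atoms: benzyl bromide, BrCc1ccccc1
Why: Williamson benzylation with two equivalents of BnBr should etherify the 4-OH and one of the two equivalent ortho hydroxyls, leaving the other ortho OH, hydrogen-bonded to the acetyl carbonyl, free for the later ring closure.

**Step 16**
Reactants: 24 4-benzyloxy-3-[2-(4-benzyloxyphenyl)-5-hydroxy-7-methoxy-4-oxochromen-8-yl]benzaldehyde; 26 2-hydroxy-4,6-bis(benzyloxy)acetophenone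
Product: 28 8-{2-benzyloxy-5-[(E)-3-(2-hydroxy-4,6-bis(benzyloxy)phenyl)-3-oxoprop-1-enyl]phenyl}-2-(4-benzyloxyphenyl)-5-hydroxy-7-methoxychromen-4-one, via aldol adduct 27 (not isolated)
Conditions: KOH, EtOH/THF, rt; then dilute HCl
Reagents that add atoms: none
Why: Claisen–Schmidt condensation: the potassium enolate of the acetophenone adds to the unhindered aldehyde and aldol 27 loses water to the conjugated E-chalcone, while the flavone unit, present as its electron-rich 5-phenoxide, should resist hydroxide at room temperature.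

**Step 17**
Reactants: 28 the (E)-2'-hydroxychalcone from step 16
Product: 30 8-{2-benzyloxy-5-[5,7-bis(benzyloxy)-4-oxo-4H-chromen-2-yl]phenyl}-2-(4-benzyloxyphenyl)-5-hydroxy-7-methoxychromen-4-one, via flavanone 29 (not isolated)
Conditions: I2 (cat.), DMSO, 120 °C
Reagents that add atoms: none
Why: Iodine-catalysed oxidative cyclization of a 2'-hydroxychalcone: oxa-Michael closure to flavanone 29, α-iodination and loss of HI should give the flavone, DMSO reoxidizing HI to I2, under conditions that aryl benzyl ethers tolerate; the E alkene is consumed.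

**Step 18**
Reactants: 30 tetra-O-benzyl derivative of the target
Product: 31 target
Conditions: H2 (1 atm), Pd/C, THF/MeOH, rt
Reagents that add atoms: none
Why: Hydrogenolysis of the four aryl benzyl ethers should free the four phenols while the 7-O-methyl ether, the chromone C2=C3 bonds and the carbonyl groups stay intact.

**Compound list**
1 | 2-hydroxyphenylacetic acid | O=C(O)Cc1ccccc1O | starting material
2 | methyl 2-(2-hydroxyphenyl)acetate | COC(=O)Cc1ccccc1O | intermediate
3 | methyl 2-(5-bromo-2-hydroxyphenyl)acetate | COC(=O)Cc1cc(Br)ccc1O | intermediate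
4 | methyl 2-(2-benzyloxy-5-bromophenyl)acetate | COC(=O)Cc1cc(Br)ccc1OCc1ccccc1 | intermediate
5 | 2-(2-benzyloxy-5-bromophenyl)acetic acid | O=C(O)Cc1cc(Br)ccc1OCc1ccccc1 | intermediate
6 | potassium monomethyl malonate | COC(=O)CC(=O)[O-].[K+] | starting material
7 | 2-(2-benzyloxy-5-bromophenyl)-1-(imidazol-1-yl)ethanone (acyl imidazolide) | O=C(Cc1cc(Br)ccc1OCc1ccccc1)n1ccnc1 | intermediate (not isolated)
8 | 4-(2-benzyloxy-5-bromophenyl)-2-(methoxycarbonyl)-3-oxobutanoic acid (formed as its magnesium chelate) | COC(=O)C(C(=O)O)C(=O)Cc1cc(Br)ccc1OCc1ccccc1 | intermediate (not isolated)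
9 | methyl 4-(2-benzyloxy-5-bromophenyl)-3-oxobutanoate | COC(=O)CC(=O)Cc1cc(Br)ccc1OCc1ccccc1 | intermediate
10 | 4-benzyloxybenzaldehyde | O=Cc1ccc(OCc2ccccc2)cc1 | starting material
11 | 1-benzyloxy-4-(2,2-dibromovinyl)benzene | BrC(Br)=Cc1ccc(OCc2ccccc2)cc1 | intermediate
12 | lithium (4-benzyloxyphenyl)acetylide | [Li]C#Cc1ccc(OCc2ccccc2)cc1 | intermediate (not isolated)
13 | 3-(4-benzyloxyphenyl)propiolic acid | O=C(O)C#Cc1ccc(OCc2ccccc2)cc1 | intermediate
14 | 3-(4-benzyloxyphenyl)propioloyl chloride | O=C(Cl)C#Cc1ccc(OCc2ccccc2)cc1 | intermediate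
15 | methyl 4-(2-benzyloxy-5-bromophenyl)-2-[3-(4-benzyloxyphenyl)prop-2-ynoyl]-3-oxobutanoate (largely enolized) | COC(=O)C(C(=O)C#Cc1ccc(OCc2ccccc2)cc1)C(=O)Cc1cc(Br)ccc1OCc1ccccc1 | intermediate
16 | methyl 2-(2-benzyloxy-5-bromobenzyl)-6-(4-benzyloxyphenyl)-4-oxo-4H-pyran-3-carboxylate | COC(=O)c1c(Cc2cc(Br)ccc2OCc2ccccc2)oc(-c2ccc(OCc3ccccc3)cc2)cc1=O | intermediate
17 | acetyl chloride | CC(=O)Cl | starting material
18 | lithium dienolate of 16 (2-benzylidene-2H-pyran-4-olate form) | [Li+].COC(=O)C1=C([O-])C=C(c2ccc(OCc3ccccc3)cc2)OC1=Cc1cc(Br)ccc1OCc1ccccc1 | intermediate (not isolated)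
19 | methyl 2-[1-(2-benzyloxy-5-bromophenyl)-2-oxopropyl]-6-(4-benzyloxyphenyl)-4-oxo-4H-pyran-3-carboxylate (racemic, largely enolized) | COC(=O)c1c(C(C(C)=O)c2cc(Br)ccc2OCc2ccccc2)oc(-c2ccc(OCc3ccccc3)cc2)cc1=O | intermediate
20 | dilithium dianion of 19 | [Li+].[Li+].COC(=O)C1=C([O-])C=C(c2ccc(OCc3ccccc3)cc2)OC1=C(C([O-])=C)c1cc(Br)ccc1OCc1ccccc1 | intermediate (not isolated)
21 | 8-(2-benzyloxy-5-bromophenyl)-2-(4-benzyloxyphenyl)-6H-chromene-4,5,7(8H)-trione (racemic keto tautomer) | O=C1CC(=O)C(c2cc(Br)ccc2OCc2ccccc2)c2oc(-c3ccc(OCc4ccccc4)cc3)cc(=O)c21 | intermediate (not isolated)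
22 | 8-(2-benzyloxy-5-bromophenyl)-2-(4-benzyloxyphenyl)-5,7-dihydroxychromen-4-one | Oc1cc(O)c2c(=O)cc(-c3ccc(OCc4ccccc4)cc3)oc2c1-c1cc(Br)ccc1OCc1ccccc1 | intermediate
23 | 8-(2-benzyloxy-5-bromophenyl)-2-(4-benzyloxyphenyl)-5-hydroxy-7-methoxychromen-4-one | COc1cc(O)c2c(=O)cc(-c3ccc(OCc4ccccc4)cc3)oc2c1-c1cc(Br)ccc1OCc1ccccc1 | intermediate
24 | 4-benzyloxy-3-[2-(4-benzyloxyphenyl)-5-hydroxy-7-methoxy-4-oxochromen-8-yl]benzaldehyde | COc1cc(O)c2c(=O)cc(-c3ccc(OCc4ccccc4)cc3)oc2c1-c1cc(C=O)ccc1OCc1ccccc1 | intermediate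
25 | 2,4,6-trihydroxyacetophenone | CC(=O)c1c(O)cc(O)cc1O | starting material
26 | 2-hydroxy-4,6-bis(benzyloxy)acetophenone | CC(=O)c1c(O)cc(OCc2ccccc2)cc1OCc1ccccc1 | intermediate
27 | aldol adduct: 8-{2-benzyloxy-5-[1-hydroxy-3-(2-hydroxy-4,6-bis(benzyloxy)phenyl)-3-oxopropyl]phenyl}-2-(4-benzyloxyphenyl)-5-hydroxy-7-methoxychromen-4-one (racemic) | COc1cc(O)c2c(=O)cc(-c3ccc(OCc4ccccc4)cc3)oc2c1-c1cc(C(O)CC(=O)c2c(O)cc(OCc3ccccc3)cc2OCc2ccccc2)ccc1OCc1ccccc1 | intermediate (not isolated)
28 | 8-{2-benzyloxy-5-[(E)-3-(2-hydroxy-4,6-bis(benzyloxy)phenyl)-3-oxoprop-1-enyl]phenyl}-2-(4-benzyloxyphenyl)-5-hydroxy-7-methoxychromen-4-one | COc1cc(O)c2c(=O)cc(-c3ccc(OCc4ccccc4)cc3)oc2c1-c1cc(/C=C/C(=O)c2c(O)cc(OCc3ccccc3)cc2OCc2ccccc2)ccc1OCc1ccccc1 | intermediate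
29 | flavanone: 8-{2-benzyloxy-5-[5,7-bis(benzyloxy)-4-oxochroman-2-yl]phenyl}-2-(4-benzyloxyphenyl)-5-hydroxy-7-methoxychromen-4-one (racemic) | COc1cc(O)c2c(=O)cc(-c3ccc(OCc4ccccc4)cc3)oc2c1-c1cc(C2CC(=O)c3c(OCc4ccccc4)cc(OCc4ccccc4)cc3O2)ccc1OCc1ccccc1 | intermediate (not isolated)
30 | 8-{2-benzyloxy-5-[5,7-bis(benzyloxy)-4-oxo-4H-chromen-2-yl]phenyl}-2-(4-benzyloxyphenyl)-5-hydroxy-7-methoxychromen-4-one | COc1cc(O)c2c(=O)cc(-c3ccc(OCc4ccccc4)cc3)oc2c1-c1cc(-c2cc(=O)c3c(OCc4ccccc4)cc(OCc4ccccc4)cc3o2)ccc1OCc1ccccc1 | intermediate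
31 | target | COc1cc(O)c2c(=O)cc(-c3ccc(O)cc3)oc2c1-c1cc(-c2cc(=O)c3c(O)cc(O)cc3o2)ccc1O | target

**Totals**
Total step count: 18
Longest linear sequence: 14 steps (steps 1–5, 9–14, 16–18, from 1 to 31)

**Steps most likely to fail**

1. Step 12 (proposed new method). The ester on C3 is cross-conjugated with the anion and may react sluggishly. The enolate oxygen may close onto the ester instead of the methyl carbanion. The amide base may open the pyranone at C6 before the dianion forms. Each of these would stop ring A from aromatizing. The fallback gives up the benzannulation and makes the biaryl bond by known cross-coupling; it sets out from 10 and comes back at 24.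
   - Flavone half: Claisen–Schmidt condensation of 10 with purchased 2-hydroxy-4,6-dimethoxyacetophenone (KOH, EtOH) would give (E)-3-(4-benzyloxyphenyl)-1-(2-hydroxy-4,6-dimethoxyphenyl)prop-2-en-1-one F1. I2/DMSO closure would give 2-(4-benzyloxyphenyl)-5,7-dimethoxychromen-4-one F2. Iodination with I2 and CF3CO2Ag, which in 5,7-dialkoxyflavones goes to C8, would give 2-(4-benzyloxyphenyl)-8-iodo-5,7-dimethoxychromen-4-one F3.
   - Aryl half: 10 would be brominated ortho to the ether (Br2, NaOAc, AcOH) to 4-benzyloxy-3-bromobenzaldehyde F4 and borylated (B2pin2, PdCl2(dppf), KOAc, dioxane) to 4-benzyloxy-3-(4,4,5,5-tetramethyl-1,3,2-dioxaborolan-2-yl)benzaldehyde F5.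
   - Union: Suzuki–Miyaura coupling of F3 with F5 (Pd(OAc)2, SPhos, K3PO4, toluene/H2O) would give 4-benzyloxy-3-[2-(4-benzyloxyphenyl)-5,7-dimethoxy-4-oxochromen-8-yl]benzaldehyde F6. Chelation-controlled cleavage of the 5-O-methyl group next to C4=O (MgI2 etherate) would deliver 24, from which steps 16 to 18 follow unchanged.

2. Step 11. The extended enolate may be acetylated on oxygen or twice, or proton transfer from the more acidic product may quench it before it is consumed, so that conversion stalls. The fallback replaces the anionic acylation by a neutral condensation; it sets out from 16 and comes back at 19. Heating 16 with N,N-dimethylacetamide dimethyl acetal (toluene, 110 °C) should condense the activated CH2 to methyl 2-[1-(2-benzyloxy-5-bromophenyl)-2-(dimethylamino)prop-1-enyl]-6-(4-benzyloxyphenyl)-4-oxo-4H-pyran-3-carboxylate F7. Mild hydrolysis of the enamine (AcOH, H2O, THF) would give 19.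

3. Step 9. The magnesium enolate or pyridine may add in conjugate fashion to the ynoyl chloride, or acylation may occur on oxygen, so that the tricarbonyl ynone is not formed cleanly. The fallback builds the pyranone from an acylketene and bypasses steps 6 to 10; it sets out from 9 and comes back at 16.
   - Condensation of 9 with pyrrolidine (toluene, water removal) would give methyl 4-(2-benzyloxy-5-bromophenyl)-3-(pyrrolidin-1-yl)but-2-enoate F8.
   - Purchased Meldrum's acid and 4-benzyloxybenzoyl chloride (pyridine, CH2Cl2) would give 5-[(4-benzyloxyphenyl)(hydroxy)methylene]-2,2-dimethyl-1,3-dioxane-4,6-dione F9.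
   - Heating F9 with F8 in toluene releases 3-(4-benzyloxyphenyl)-3-oxoprop-1-en-1-one F10 (the aroylketene). Its [4+2] capture by the enamine, followed by loss of pyrrolidine, should give 16.

**Further compounds**
F1 | step 12 | (E)-3-(4-benzyloxyphenyl)-1-(2-hydroxy-4,6-dimethoxyphenyl)prop-2-en-1-one | COc1cc(O)c(C(=O)/C=C/c2ccc(OCc3ccccc3)cc2)c(OC)c1
F2 | step 12 | 2-(4-benzyloxyphenyl)-5,7-dimethoxychromen-4-one | COc1cc(OC)c2c(=O)cc(-c3ccc(OCc4ccccc4)cc3)oc2c1
F3 | step 12 | 2-(4-benzyloxyphenyl)-8-iodo-5,7-dimethoxychromen-4-one | COc1cc(OC)c2c(=O)cc(-c3ccc(OCc4ccccc4)cc3)oc2c1I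
F4 | step 12 | 4-benzyloxy-3-bromobenzaldehyde | O=Cc1ccc(OCc2ccccc2)c(Br)c1
F5 | step 12 | 4-benzyloxy-3-(4,4,5,5-tetramethyl-1,3,2-dioxaborolan-2-yl)benzaldehyde | O=Cc1ccc(OCc2ccccc2)c(B2OC(C)(C)C(C)(C)O2)c1
F6 | step 12 | 4-benzyloxy-3-[2-(4-benzyloxyphenyl)-5,7-dimethoxy-4-oxochromen-8-yl]benzaldehyde | COc1cc(OC)c2c(=O)cc(-c3ccc(OCc4ccccc4)cc3)oc2c1-c1cc(C=O)ccc1OCc1ccccc1
F7 | step 11 | methyl 2-[1-(2-benzyloxy-5-bromophenyl)-2-(dimethylamino)prop-1-enyl]-6-(4-benzyloxyphenyl)-4-oxo-4H-pyran-3-carboxylate | COC(=O)c1c(C(=C(C)N(C)C)c2cc(Br)ccc2OCc2ccccc2)oc(-c2ccc(OCc3ccccc3)cc2)cc1=O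
F8 | step 9 | methyl 4-(2-benzyloxy-5-bromophenyl)-3-(pyrrolidin-1-yl)but-2-enoate | COC(=O)C=C(Cc1cc(Br)ccc1OCc1ccccc1)N1CCCC1
F9 | step 9 | 5-[(4-benzyloxyphenyl)(hydroxy)methylene]-2,2-dimethyl-1,3-dioxane-4,6-dione | CC1(C)OC(=O)C(=C(O)c2ccc(OCc3ccccc3)cc2)C(=O)O1
F10 | step 9 | 3-(4-benzyloxyphenyl)-3-oxoprop-1-en-1-one (aroylketene) | O=C=CC(=O)c1ccc(OCc2ccccc2)cc1
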